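The data are simulated from invented constants.

- Substrate charged is conserved. At the last reading, the four amounts sum to 102% in ochre and 105% in violet, near the charge, so the question is how that charge divides.

| setting | ochre | violet | summer | midnight |
|---|---|---|---|---|
| substrate | 0.020 M | 0.020 M | 0.020 M | 0.020 M |
| reagent | 2.5 equiv | 7.1 equiv | 4.00 equiv | 8.00 equiv |
| remark | run made earlier | run made earlier |  |  |
| time |  |  | 3.0 h | 3.0 h |

| run | time / min | isomer of the product / % | side product / % | substrate / % | target / % |
|---|---|---|---|---|---|
| ochre | 5.00 | 2 | 12 | 81 | 7 |
| ochre | 15.0 | 0 | 31 | 51 | 17 |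
| ochre | 25.0 | 1 | 39 | 35 | 23 |
| ochre | 40.0 | 0 | 52 | 17 | 29 |
| ochre | 50.0 | 6 | 56 | 13 | 29 |
| ochre | 80.0 | 5 | 61 | 1 | 28 |
| ochre | 90.0 | 7 | 64 | 2 | 29 |
| violet | 12.0 | 0 | 24 | 41 | 37 |
| violet | 25.0 | 1 | 33 | 17 | 46 |
| violet | 40.0 | 7 | 36 | 6 | 53 |
| violet | 50.0 | 9 | 36 | 4 | 52 |
| violet | 60.0 | 10 | 34 | 2 | 51 |
| violet | 80.0 | 12 | 36 | 0 | 51 |
| violet | 90.0 | 12 | 40 | 0 | 53 |

(each reading ± 1.5 percentage points)

- which of these there is most of at the end, counted by the substrate in it, summer (substrate / target / isomer of the product / side product)
- which of these there is most of at the end, counted by the substrate in it, midnight (substrate / target / isomer of the product / side product)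
- how much there is at the end of the one of these that leads, in percent of the substrate charged: summer
- how much there is at the end of the one of these that leads, in percent of the substrate charged: midnight

- Substrate charge: it stays 0.020 M in ochre, violet, summer and midnight, so this reckoning is read at that charge.
- Time: ochre's substrate falls at 0.0446 min⁻¹, a half-life of 15.5 min. That pace leaves 0.0326% after 3.0 h, and summer carries more reagent than ochre. So 3.0 h should see the division finished.
- Reagent: if one reagent is spent per substrate, summer spends at most a quarter of its reagent charge, so reagent stays in excess, a pseudo-first-order condition.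
- Target plus isomer of the product over side product reads 0.562 in ochre and 1.62 in violet. Per equivalent, these agree. Pooled, they give a selectivity factor of 0.228 per equivalent.
- Violet's last reading puts isomer over target at 0.226, taken here as a plateau.
- The crossing charge, the reagent charge at which target equals side product at the end, is therefore 5.38 equivalents. In this reckoning, at 0.020 M of substrate, target over side product at the end is the reagent charge divided by it.
- Summer lies below the crossing, so this reckoning has side product leading at 52.3%. Midnight lies above it, so target leads at 52.7%.
- The forecast, with figures of its own that differ slightly from these, gives side product at 53% (49% to 57%) for summer and target at 52% (47% to 56%) for midnight, holding that “target formation scales with reagent, while the side-product route is reagent-independent”.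
- Summer ends with side product leading at 52.2%. Midnight ends with target leading at 51.0%.

    substrate + reagent → target (k = 0.00560 L mol⁻¹ s⁻¹)
    substrate → side product (k = 4.60 × 10⁻⁴ s⁻¹)
    target ⇌ isomer of the product (K = 0.280, k = 9.90 × 10⁻⁵ s⁻¹)

- Summer's target over side product comes to 0.718, against 0.743 from the crossing. Midnight's comes to 1.46, against 1.49.
- The neighbour of summer charged with 1.60 equiv lies below the crossing, and the same division gives it a target over side product of 0.297. That flask ends with 20.6% target and 73.6% side product, a ratio of 0.280.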